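## Analysis of the target

The target (18) is an isoflavan quinone. Its core is a 3,4-dihydro-2H-1-benzopyran whose benzo ring (ring A) carries methoxy groups at C6 and C7. C3 of the pyran ring (ring C) is bonded to C5 of a 2,3-dimethoxy-1,4-benzoquinone (ring B, isoflavan positions C1' to C6', carbonyls at C2' and C5'). The only stereocentre is C3, and the SMILES assigns it (S) (CIP order C2 > C1' > C4 > H). It is a tertiary C–H flanked by the O-methylene C2, the benzylic methylene C4 and ring B. It has no neighbouring stereocentre and no heteroatom of its own, so its sense must come from a reagent or catalyst. The quinone is the sensitive group: it is electrophilic, easily reduced, and can enolise through C3–H towards a quinone methide, which would erase the stereocentre. It should therefore appear last and under near-neutral conditions. Ring A is a 1,2,4-trioxygenated benzene and is itself oxidisable, so the final oxidation must single out ring B. Two phenol-level oxygens, O1 on ring A and O2' on ring B, must be kept apart, because either could close a ring onto C2. The strategy rests on the pair C2/C3: C3 bears ring B and C4, while C2 is a terminal carbon on oxygen. That is the pattern an anti-Markovnikov hydroboration leaves on a 1,1-disubstituted alkene C2=C3.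

## Retrosynthetic reasoning

**Quinone back to a phenol (18 to 17 to 16).** No skeletal bond is cut. In phenol 17 the hydroxyl sits at C2', both ortho positions are substituted and the para carbon C5' carries hydrogen, so a Teuber oxidation can only give the 2',5'-quinone. The quinone then exists in the last flask only. Phenol 17 is carried as its methoxymethyl ether 16, because a free O2' would compete with O1 in the ring closure.

**Pyran ring opened at O1–C2 (16 to 15 to 14).** The alkyl–oxygen bond is cut, not the aryl–oxygen bond O1–C8a. The aryl–oxygen bond is already present in the commercial phenol 7, and making it late would need a metal-catalysed coupling on an electron-rich ring. O1–C2 closes by a Mitsunobu reaction at a primary carbon that is not stereogenic, so C3 is not at risk. Phenol-alcohol 15 comes from silyl ether 14, and the silyl group keeps O1 apart from O2'.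

**C2–O and C3–H traced to an alkene (14 to 13 to 11 and 12).** The primary alcohol 14 is the oxidation product of primary boronate 13. Boronate 13 is the anti-Markovnikov adduct of pinacolborane 12 with the 1,1-disubstituted alkene 11. This is the one point where C3 becomes stereogenic. No skeletal bond is formed, and all C–C bonds are in place before the stereocentre exists. The forward reaction must add hydrogen to one face of the aryl-bearing alkene carbon and boron to the terminal carbon.

**C4–C4a by a sigmatropic shift (11 to 10 to 8).** The 2-arylallyl unit on ring A is cut at C4–C4a and traced to allyl aryl ether 8 through an aromatic Claisen rearrangement. The rearrangement places the chain ortho to the phenol oxygen and, at the less hindered of the two ortho carbons, para to a methoxy group. That is the C4a position. It also unveils the phenol (in 10) that later becomes O1. Silylation then gives 11.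

**Ether bond (8 to 6 and 7).** The O–CH2 bond of 8 is cut to allylic alcohol 6 and phenol 7. The allyl unit is symmetric (both termini are CH2), so direct and allylic substitution give the same ether.

**Aryl–vinyl bond (6 to 4 and 5, 4 to 2 to 1).** The bond between ring B and the alkene carbon is cut to aryl boronate 4 and vinyl bromide 5, joined by a Suzuki–Miyaura coupling. Boronate 4 comes from methoxymethyl ether 2 by directed ortho-lithiation (through aryllithium 3) and borylation, and 2 from phenol 1. The methoxymethyl group serves twice: it directs the metalation and later masks O2'.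

## Alternatives that were turned down

**Alternative 1:** The C3–C1' bond is cut. Ring B enters as the electrophile 2,3-dimethoxy-1,4-benzoquinone (A2) and C3 as the α-carbon of 3-(2-bromo-4,5-dimethoxyphenyl)propanal (A1).
- Forward key step: a diarylprolinol silyl ether converts A1 into its enamine, which adds to one of the two equivalent free ring carbons of A2. Tautomerisation to the hydroquinone and closure of the ortho hydroxyl onto the aldehyde give lactol A3, (3S)-3-[(2-bromo-4,5-dimethoxyphenyl)methyl]-6,7-dimethoxy-2,3-dihydro-1-benzofuran-2,5-diol.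
- For: a C–C bond and the stereocentre are made together, ring B arrives with both methoxy groups and almost at the quinone oxidation level, and the route would probably be three or four steps shorter than the chosen one. On step count and convergence this alternative is stronger.
- Against: in A3 the stereocentre is α to a masked aldehyde, so it can epimerise by ring–chain tautomerism, and the lactol can dehydrate to a benzofuran, which destroys C3. The quinone A2 is also an oxidant for the hydroquinone product. After reduction of the lactol, O1–C8a must be made by a metal-catalysed C–O coupling on an electron-rich aryl bromide. The hydroquinone hydroxyls would have to be protected first, and β-hydride loss from the alkoxide would compete.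
- Comparison: the chosen strategy is longer, but C3 never sits next to a carbonyl group, and the ring is closed at an sp3 carbon under Mitsunobu conditions with O1 in place from the start.

**Alternative 2:** Both bonds from ring A to the pyran ring, C4–C4a and O1–C8a, are cut at once. This gives 4-iodo-1,2-dimethoxybenzene (A4) and (2S)-3-bromo-2-[3,4-dimethoxy-2-(methoxymethoxy)phenyl]propan-1-ol (A5).
- Forward key step: a palladium catalyst with a strained bicyclic alkene cocatalyst (Catellani conditions) alkylates the C–H ortho to iodine with the bromide arm of A5. The alcohol then closes on the ipso carbon to give chroman A6, (3S)-3-[3,4-dimethoxy-2-(methoxymethoxy)phenyl]-6,7-dimethoxychroman, which has the structure of 16.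
- For: the whole pyran ring is laid onto a simple iodoarene in one operation, which is the most convergent ring construction considered.
- Against: the stereocentre is only moved into A5, which needs its own enantioselective synthesis of much the same kind as the key step chosen here, so nothing is saved overall. The benzylic C3–H of A5 is β to bromide, and carbonate base at high temperature should eliminate HBr to the achiral allylic alcohol. A4 has two free ortho positions, so double alkylation and the wrong ortho site compete. The terminating aryl–O reductive elimination is a slow step for palladium.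
- Comparison: this alternative is stronger on ring-forming economy. The chosen strategy makes every skeletal bond before C3 is stereogenic and exposes it afterwards only to mild C–O chemistry.

**Alternative 3:** C3 is taken as the ring carbon of the prochiral oxetane A7, 3-[2,5-bis(benzyloxy)-3,4-dimethoxyphenyl]oxetane, whose two CH2–O arms are enantiotopic.
- Forward key step: a chiral squaramide hydrogen-bond donor with a silyl bromide opens one arm by bromide attack. The product is A8, {(2R)-2-[2,5-bis(benzyloxy)-3,4-dimethoxyphenyl]-3-bromopropoxy}trimethylsilane.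
- For: desymmetrisation of 3-aryl oxetanes is a well-founded way to this kind of benzylic stereocentre, and the two arms emerge differentiated. The dibenzyl hydroquinone would give the quinone by hydrogenolysis and mild oxidation, which is cleaner than oxidising a monophenol. On that last point this alternative is stronger.
- Against: (R)-A8 maps onto the (S) target only if the brominated carbon becomes C2 and the silyloxy arm becomes C4. Displacement of this β-branched bromide by phenol 7 competes with elimination through the benzylic hydrogen, which gives an achiral allyl ether. The C4–C4a bond must then be made by a Friedel–Crafts closure of a primary electrophile β to an electron-rich aryl group, where aryl participation can shift ring B and scramble C3. A7 itself needs a separate arylation of a four-membered ring, and its ortho benzyloxy group may disturb the catalyst.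
- Comparison: both strategies set C3 by catalyst control at a prochiral carbon. In the oxetane route a C–C bond must still be made next to the new stereocentre. In the chosen route only two C–O bonds follow it, neither at C3.

Key step: step 7

Remark on the chemistry: which antipode of the iminopyridine-oxazoline ligand delivers hydride to the Re face of the internal alkene carbon of 11 is not predicted here. The route assumes the antipode that does (both come from the two commercial antipodes of tert-leucinol), to be confirmed on the first run.

## Route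

Step 1
Reactants: 1 2,3-dimethoxyphenol
Product: 2 1,2-dimethoxy-3-(methoxymethoxy)benzene
Conditions: chloromethyl methyl ether, iPr2NEt, CH2Cl2, 0 °C to rt
Reagents that add atoms: chloromethyl methyl ether, COCCl
Why: O-alkylation of a phenol with an α-chloro ether (acetal protection). The acetal later directs the metalation and masks O2' until the end.

Step 2
Reactants: 2 1,2-dimethoxy-3-(methoxymethoxy)benzene
Product: 4 2-[3,4-dimethoxy-2-(methoxymethoxy)phenyl]-4,4,5,5-tetramethyl-1,3,2-dioxaborolane, via aryllithium 3 (not isolated)
Conditions: n-BuLi, TMEDA, THF, 0 °C; then 2-isopropoxy-4,4,5,5-tetramethyl-1,3,2-dioxaborolane, −78 °C to rt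
Reagents that add atoms: 2-isopropoxy-4,4,5,5-tetramethyl-1,3,2-dioxaborolane, CC(C)OB1OC(C)(C)C(C)(C)O1
Why: Directed ortho-metalation. The chelating methoxymethoxy group is the stronger director and its only free ortho carbon is the future C1', so lithiation there should prevail over the site next to the methoxy group. The borate ester traps the aryllithium as the pinacol boronate.

Step 3
Reactants: 4 2-[3,4-dimethoxy-2-(methoxymethoxy)phenyl]-4,4,5,5-tetramethyl-1,3,2-dioxaborolane; 5 2-bromoprop-2-en-1-ol
Product: 6 2-[3,4-dimethoxy-2-(methoxymethoxy)phenyl]prop-2-en-1-ol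
Conditions: Pd(dppf)Cl2 (cat.), K2CO3, dioxane/H2O, 80 °C
Reagents that add atoms: none
Why: Suzuki–Miyaura coupling. Zerovalent palladium inserts into the vinyl C–Br bond, the boronate transmetalates under carbonate activation, and reductive elimination forms the aryl–vinyl bond. The free allylic hydroxyl is tolerated.

Step 4
Reactants: 6 2-[3,4-dimethoxy-2-(methoxymethoxy)phenyl]prop-2-en-1-ol; 7 3,4-dimethoxyphenol
Product: 8 1-[3-(3,4-dimethoxyphenoxy)prop-1-en-2-yl]-3,4-dimethoxy-2-(methoxymethoxy)benzene
Conditions: PPh3, DIAD, THF, 0 °C to rt
Reagents that add atoms: none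
Why: Mitsunobu etherification of a primary allylic alcohol with a phenol. Both allyl termini are CH2, so direct and allylic displacement lead to the same ether.

Step 5
Reactants: 8 1-[3-(3,4-dimethoxyphenoxy)prop-1-en-2-yl]-3,4-dimethoxy-2-(methoxymethoxy)benzene
Product: 10 2-{2-[3,4-dimethoxy-2-(methoxymethoxy)phenyl]prop-2-en-1-yl}-4,5-dimethoxyphenol, via ortho-dienone 9 (not isolated)
Conditions: PhNEt2, 190 °C, sealed tube, argon
Reagents that add atoms: none
Why: Aromatic Claisen rearrangement. The [3,3] shift should go mainly to the ortho carbon para to a methoxy group, not to the one wedged between two oxygens, and the dienone tautomerises to the phenol. The basic amine solvent protects the acetal and keeps the new phenol from adding to the alkene.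

Step 6
Reactants: 10 2-{2-[3,4-dimethoxy-2-(methoxymethoxy)phenyl]prop-2-en-1-yl}-4,5-dimethoxyphenol
Product: 11 tert-butyl(2-{2-[3,4-dimethoxy-2-(methoxymethoxy)phenyl]prop-2-en-1-yl}-4,5-dimethoxyphenoxy)dimethylsilane
Conditions: tert-butyldimethylsilyl chloride, imidazole, DMF, rt
Reagents that add atoms: tert-butyldimethylsilyl chloride, CC(C)(C)[Si](C)(C)Cl
Why: Silylation of a phenol. It removes the only acidic proton before the hydride catalysis and is orthogonal to the methoxymethyl ether on ring B.

Step 7
Reactants: 11 tert-butyl(2-{2-[3,4-dimethoxy-2-(methoxymethoxy)phenyl]prop-2-en-1-yl}-4,5-dimethoxyphenoxy)dimethylsilane; 12 pinacolborane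
Product: 13 tert-butyl(2-{(2S)-2-[3,4-dimethoxy-2-(methoxymethoxy)phenyl]-3-(4,4,5,5-tetramethyl-1,3,2-dioxaborolan-2-yl)propyl}-4,5-dimethoxyphenoxy)dimethylsilane
Conditions: CoCl2·L* (3 mol%; L* = single antipode of 2-(4-tert-butyl-4,5-dihydro-1,3-oxazol-2-yl)-6-[1-(2,6-diisopropylphenylimino)ethyl]pyridine), NaBHEt3 (9 mol%), 12 (1.5 equiv), THF, 25 °C
Reagents that add atoms: pinacolborane (12), [H]B1OC(C)(C)C(C)(C)O1
Why: NaBHEt3 reduces the CoCl2 complex to a low-valent cobalt hydride held by the tridentate ligand; the alkene of 11 inserts into Co–H with cobalt at the unhindered terminal carbon (C2) and hydrogen at the aryl-bearing carbon (C3), and σ-bond metathesis of the primary alkylcobalt with 12 releases 13 and regenerates the hydride. The closest known reaction type is the cobalt-catalysed enantioselective anti-Markovnikov hydroboration of α-alkylstyrenes with iminopyridine-oxazoline ligands. No ring is closed. C3 is set in the insertion step under catalyst control: the oxazoline substituent and the 2,6-diisopropylphenyl imine arm form a pocket that takes the flat ring B on one side and the sp3 arylmethyl arm on the other, so that hydride reaches the Re face of C3 and 13 is (S). The step needs enantiofacial selectivity, boron at C2 only, and no migration of the double bond into conjugation towards C4. The steric difference between the two alkene carbons fixes the regiochemistry, the contrast between aryl and CH2Ar gives the catalyst its facial handle, and the silyl cap leaves no acidic proton to quench the hydride or 12. The stereocentre is β to boron and is not involved when the C–B bond is oxidised.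

Step 8
Reactants: 13 tert-butyl(2-{(2S)-2-[3,4-dimethoxy-2-(methoxymethoxy)phenyl]-3-(4,4,5,5-tetramethyl-1,3,2-dioxaborolan-2-yl)propyl}-4,5-dimethoxyphenoxy)dimethylsilane
Product: 14 (2S)-3-{2-[(tert-butyldimethylsilyl)oxy]-4,5-dimethoxyphenyl}-2-[3,4-dimethoxy-2-(methoxymethoxy)phenyl]propan-1-ol
Conditions: NaBO3·4H2O, THF/H2O, rt
Reagents that add atoms: sodium perborate tetrahydrate (written as the peroxoborate dimer), [Na+].[Na+].O[B-]1(O)OO[B-](O)(O)OO1.O.O.O.O.O.O
Why: Oxidation of an alkylboronate. Peroxide adds to boron and the CH2 group migrates from boron to oxygen. The mild perborate should leave the aryl silyl ether and the electron-rich rings alone, and C3 is untouched.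

Step 9
Reactants: 14 (2S)-3-{2-[(tert-butyldimethylsilyl)oxy]-4,5-dimethoxyphenyl}-2-[3,4-dimethoxy-2-(methoxymethoxy)phenyl]propan-1-ol
Product: 15 2-{(2S)-2-[3,4-dimethoxy-2-(methoxymethoxy)phenyl]-3-hydroxypropyl}-4,5-dimethoxyphenol
Conditions: Bu4NF, AcOH, THF, 0 °C to rt
Reagents that add atoms: none
Why: Fluoride cleaves the aryl silyl ether. The acetic acid buffer keeps the electron-rich phenol protonated and away from air oxidation, and the methoxymethyl ether is inert to fluoride.

Step 10
Reactants: 15 2-{(2S)-2-[3,4-dimethoxy-2-(methoxymethoxy)phenyl]-3-hydroxypropyl}-4,5-dimethoxyphenol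
Product: 16 (3S)-3-[3,4-dimethoxy-2-(methoxymethoxy)phenyl]-6,7-dimethoxy-3,4-dihydro-2H-1-benzopyran
Conditions: PPh3, DIAD, THF (0.02 M), 0 °C to rt
Reagents that add atoms: none
Why: Intramolecular Mitsunobu etherification. The ring A phenol displaces the activated primary hydroxyl at C2 in a 6-exo-tet closure of the pyran ring. C2 is not stereogenic, so C3 keeps its configuration. The acetal on O2' rules out the competing five-membered closure.

Step 11
Reactants: 16 (3S)-3-[3,4-dimethoxy-2-(methoxymethoxy)phenyl]-6,7-dimethoxy-3,4-dihydro-2H-1-benzopyran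
Product: 17 6-[(3S)-6,7-dimethoxy-3,4-dihydro-2H-1-benzopyran-3-yl]-2,3-dimethoxyphenol
Conditions: HCl (3 M aq.), MeOH, 45 °C, argon
Reagents that add atoms: none
Why: Acid-catalysed acetal exchange removes the methoxymethyl group. The methanol solvent traps the oxocarbenium fragment before it can alkylate the electron-rich rings. The methyl ethers, the chroman ether and C3 are stable to dilute acid.

Step 12
Reactants: 17 6-[(3S)-6,7-dimethoxy-3,4-dihydro-2H-1-benzopyran-3-yl]-2,3-dimethoxyphenol
Product: 18 5-[(3S)-6,7-dimethoxy-3,4-dihydro-2H-1-benzopyran-3-yl]-2,3-dimethoxycyclohexa-2,5-diene-1,4-dione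
Conditions: (KSO3)2NO (2.5 equiv), KH2PO4 (aq.), acetone/H2O, 0 °C to rt
Reagents that add atoms: potassium nitrosodisulfonate, [K+].[K+].[O]N(S(=O)(=O)[O-])S(=O)(=O)[O-]
Why: Teuber oxidation. The nitroxyl radical abstracts the phenol hydrogen, a second radical couples at the free para carbon C5', and loss of imidodisulfonate gives the para-quinone. Both ortho positions are blocked and ring A has no hydroxyl, so only ring B should react. The near-neutral buffer should keep C3–H from enolising.

## Compound list

1 | 2,3-dimethoxyphenol | COc1cccc(O)c1OC | starting material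
2 | 1,2-dimethoxy-3-(methoxymethoxy)benzene | COCOc1cccc(OC)c1OC | intermediate
3 | [3,4-dimethoxy-2-(methoxymethoxy)phenyl]lithium | [Li]c1ccc(OC)c(OC)c1OCOC | intermediate (not isolated)
4 | 2-[3,4-dimethoxy-2-(methoxymethoxy)phenyl]-4,4,5,5-tetramethyl-1,3,2-dioxaborolane | COCOc1c(B2OC(C)(C)C(C)(C)O2)ccc(OC)c1OC | intermediate
5 | 2-bromoprop-2-en-1-ol | OCC(Br)=C | starting material
6 | 2-[3,4-dimethoxy-2-(methoxymethoxy)phenyl]prop-2-en-1-ol | C=C(CO)c1ccc(OC)c(OC)c1OCOC | intermediate
7 | 3,4-dimethoxyphenol | COc1ccc(O)cc1OC | starting material
8 | 1-[3-(3,4-dimethoxyphenoxy)prop-1-en-2-yl]-3,4-dimethoxy-2-(methoxymethoxy)benzene | C=C(COc1ccc(OC)c(OC)c1)c1ccc(OC)c(OC)c1OCOC | intermediate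
9 | 6-{2-[3,4-dimethoxy-2-(methoxymethoxy)phenyl]prop-2-en-1-yl}-3,4-dimethoxycyclohexa-2,4-dien-1-one (racemic at C6) | O=C1C=C(OC)C(OC)=CC1CC(=C)c1ccc(OC)c(OC)c1OCOC | intermediate (not isolated)
10 | 2-{2-[3,4-dimethoxy-2-(methoxymethoxy)phenyl]prop-2-en-1-yl}-4,5-dimethoxyphenol | C=C(Cc1cc(OC)c(OC)cc1O)c1ccc(OC)c(OC)c1OCOC | intermediate
11 | tert-butyl(2-{2-[3,4-dimethoxy-2-(methoxymethoxy)phenyl]prop-2-en-1-yl}-4,5-dimethoxyphenoxy)dimethylsilane | C=C(Cc1cc(OC)c(OC)cc1O[Si](C)(C)C(C)(C)C)c1ccc(OC)c(OC)c1OCOC | intermediate
12 | pinacolborane (4,4,5,5-tetramethyl-1,3,2-dioxaborolane) | [H]B1OC(C)(C)C(C)(C)O1 | starting material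
13 | tert-butyl(2-{(2S)-2-[3,4-dimethoxy-2-(methoxymethoxy)phenyl]-3-(4,4,5,5-tetramethyl-1,3,2-dioxaborolan-2-yl)propyl}-4,5-dimethoxyphenoxy)dimethylsilane | CC1(C)OB(C[C@@H](Cc2cc(OC)c(OC)cc2O[Si](C)(C)C(C)(C)C)c2ccc(OC)c(OC)c2OCOC)OC1(C)C | intermediate
14 | (2S)-3-{2-[(tert-butyldimethylsilyl)oxy]-4,5-dimethoxyphenyl}-2-[3,4-dimethoxy-2-(methoxymethoxy)phenyl]propan-1-ol | OC[C@@H](Cc1cc(OC)c(OC)cc1O[Si](C)(C)C(C)(C)C)c1ccc(OC)c(OC)c1OCOC | intermediate
15 | 2-{(2S)-2-[3,4-dimethoxy-2-(methoxymethoxy)phenyl]-3-hydroxypropyl}-4,5-dimethoxyphenol | OC[C@@H](Cc1cc(OC)c(OC)cc1O)c1ccc(OC)c(OC)c1OCOC | intermediate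
16 | (3S)-3-[3,4-dimethoxy-2-(methoxymethoxy)phenyl]-6,7-dimethoxy-3,4-dihydro-2H-1-benzopyran | COc1ccc([C@H]2COc3cc(OC)c(OC)cc3C2)c(OCOC)c1OC | intermediate
17 | 6-[(3S)-6,7-dimethoxy-3,4-dihydro-2H-1-benzopyran-3-yl]-2,3-dimethoxyphenol | COc1ccc([C@H]2COc3cc(OC)c(OC)cc3C2)c(O)c1OC | intermediate
18 | 5-[(3S)-6,7-dimethoxy-3,4-dihydro-2H-1-benzopyran-3-yl]-2,3-dimethoxycyclohexa-2,5-diene-1,4-dione | COC1=C(OC)C(=O)C([C@H]2COc3cc(OC)c(OC)cc3C2)=CC1=O | target

## Step count and risk

Total step count: 12. Longest linear sequence: 12 steps, from 1 to 18. Compounds 5, 7 and 12 enter as commercial partners.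

**Step 7 (key step).** The facial discrimination may be poor, because the ortho methoxymethoxy group twists ring B out of the alkene plane, so the catalyst sees less contrast between ring B and the bulky arylmethyl arm. Insertion may also be slow at this crowded alkene, and the hydride could then move the double bond towards C4. The fallback sets C3 by dynamic kinetic resolution instead of alkene-face selection. It sets out from 11 and returns at 14. Alkene 11 is hydroborated without selectivity by 9-borabicyclo[3.3.1]nonane to the racemic 9-{3-[2-(tert-butyldimethylsilyloxy)-4,5-dimethoxyphenyl]-2-[3,4-dimethoxy-2-(methoxymethoxy)phenyl]propyl}-9-borabicyclo[3.3.1]nonane F1. This is oxidised with NaBO3·4H2O to racemic 3-[2-(tert-butyldimethylsilyloxy)-4,5-dimethoxyphenyl]-2-[3,4-dimethoxy-2-(methoxymethoxy)phenyl]propan-1-ol F2, and then with Dess–Martin periodinane to racemic 3-[2-(tert-butyldimethylsilyloxy)-4,5-dimethoxyphenyl]-2-[3,4-dimethoxy-2-(methoxymethoxy)phenyl]propanal F3. Hydrogenation of F3 with a RuCl2(chiral spiro diphosphine)(chiral 1,2-diamine) precatalyst, catalytic KOtBu and H2 in iPrOH should give (S)-14, with the catalyst antipode chosen accordingly. Under these conditions the α-aryl aldehyde racemises through its enolate faster than it is reduced. The base is kept catalytic to spare the aryl silyl ether.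

**Step 5.** The rearrangement may partly go to the ortho carbon between the two oxygens. Prolonged heating may also degrade the acetal or let the new phenol add across the styrene-type alkene. The fallback forms C4–C4a by cross-coupling, where the position is fixed by a halogen. It sets out from 6 and 7 and returns at 11. Phenol 7 is brominated with N-bromosuccinimide para to its 3-methoxy group to give 2-bromo-4,5-dimethoxyphenol F4. This is silylated to (2-bromo-4,5-dimethoxyphenoxy)(tert-butyl)dimethylsilane F5. Miyaura borylation (bis(pinacolato)diboron, Pd(dppf)Cl2, KOAc, dioxane) then gives tert-butyl[4,5-dimethoxy-2-(4,4,5,5-tetramethyl-1,3,2-dioxaborolan-2-yl)phenoxy]dimethylsilane F6. Alcohol 6 is converted with methyl chloroformate and pyridine into 2-[3,4-dimethoxy-2-(methoxymethoxy)phenyl]prop-2-en-1-yl methyl carbonate F7. Allyl–aryl coupling of F6 with F7 (Pd2(dba)3, PPh3, THF, 60 °C, through a symmetric π-allyl complex of divalent palladium, the carbonate supplying the methoxide base) gives 11.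

**Step 12.** The oxidation may be slow at the hindered phenol, ring A may be attacked if a stronger oxidant is substituted, and the product may racemise by enolisation through C3–H if the medium turns basic. The fallback introduces the C5' oxygen through nitrogen. It sets out from 17 and returns at 18. Azo coupling of the phenoxide of 17 with benzenediazonium chloride can only occur at the free para carbon and gives 6-[(3S)-6,7-dimethoxy-3,4-dihydro-2H-1-benzopyran-3-yl]-2,3-dimethoxy-4-[(E)-phenyldiazenyl]phenol F8. Reductive cleavage with Na2S2O4 gives 4-amino-6-[(3S)-6,7-dimethoxy-3,4-dihydro-2H-1-benzopyran-3-yl]-2,3-dimethoxyphenol F9. This para-aminophenol is oxidised by FeCl3 in dilute aqueous acid through the quinone imine, which hydrolyses to 18.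

**Step 3.** The electron-rich, ortho-oxygenated boronate may lose boron by protonolysis before it transmetalates, and the small bromo alcohol may be consumed by side reactions at palladium. The fallback builds the alkene by carbonyl olefination, bypasses steps 2 to 4, and links ring A first. It sets out from 2 (through aryllithium 3) and 7 and returns at 8. Phenol 7 is alkylated with 2-chloro-N-methoxy-N-methylacetamide (K2CO3, acetone) to 2-(3,4-dimethoxyphenoxy)-N-methoxy-N-methylacetamide F10. Addition of 3 to F10 gives 1-[3,4-dimethoxy-2-(methoxymethoxy)phenyl]-2-(3,4-dimethoxyphenoxy)ethan-1-one F11. Wittig methylenation of F11 with methylenetriphenylphosphorane gives 8.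

## Further compounds

F1 | step 7 | 9-{3-[2-(tert-butyldimethylsilyloxy)-4,5-dimethoxyphenyl]-2-[3,4-dimethoxy-2-(methoxymethoxy)phenyl]propyl}-9-borabicyclo[3.3.1]nonane (racemic) | COCOc1c(C(CB2C3CCCC2CCC3)Cc2cc(OC)c(OC)cc2O[Si](C)(C)C(C)(C)C)ccc(OC)c1OC
F2 | step 7 | racemic 3-[2-(tert-butyldimethylsilyloxy)-4,5-dimethoxyphenyl]-2-[3,4-dimethoxy-2-(methoxymethoxy)phenyl]propan-1-ol | OCC(Cc1cc(OC)c(OC)cc1O[Si](C)(C)C(C)(C)C)c1ccc(OC)c(OC)c1OCOC
F3 | step 7 | racemic 3-[2-(tert-butyldimethylsilyloxy)-4,5-dimethoxyphenyl]-2-[3,4-dimethoxy-2-(methoxymethoxy)phenyl]propanal | O=CC(Cc1cc(OC)c(OC)cc1O[Si](C)(C)C(C)(C)C)c1ccc(OC)c(OC)c1OCOC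
F4 | step 5 | 2-bromo-4,5-dimethoxyphenol | Oc1cc(OC)c(OC)cc1Br
F5 | step 5 | (2-bromo-4,5-dimethoxyphenoxy)(tert-butyl)dimethylsilane | CC(C)(C)[Si](C)(C)Oc1cc(OC)c(OC)cc1Br
F6 | step 5 | tert-butyl[4,5-dimethoxy-2-(4,4,5,5-tetramethyl-1,3,2-dioxaborolan-2-yl)phenoxy]dimethylsilane | CC(C)(C)[Si](C)(C)Oc1cc(OC)c(OC)cc1B1OC(C)(C)C(C)(C)O1
F7 | step 5 | 2-[3,4-dimethoxy-2-(methoxymethoxy)phenyl]prop-2-en-1-yl methyl carbonate | C=C(COC(=O)OC)c1ccc(OC)c(OC)c1OCOC
F8 | step 12 | 6-[(3S)-6,7-dimethoxy-3,4-dihydro-2H-1-benzopyran-3-yl]-2,3-dimethoxy-4-[(E)-phenyldiazenyl]phenol | COc1c(/N=N/c2ccccc2)cc([C@H]2COc3cc(OC)c(OC)cc3C2)c(O)c1OC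
F9 | step 12 | 4-amino-6-[(3S)-6,7-dimethoxy-3,4-dihydro-2H-1-benzopyran-3-yl]-2,3-dimethoxyphenol | COc1c(N)cc([C@H]2COc3cc(OC)c(OC)cc3C2)c(O)c1OC
F10 | step 3 | 2-(3,4-dimethoxyphenoxy)-N-methoxy-N-methylacetamide | COc1ccc(OCC(=O)N(C)OC)cc1OC
F11 | step 3 | 1-[3,4-dimethoxy-2-(methoxymethoxy)phenyl]-2-(3,4-dimethoxyphenoxy)ethan-1-one | COCOc1c(C(=O)COc2ccc(OC)c(OC)c2)ccc(OC)c1OC
A1 | alternative 1 | 3-(2-bromo-4,5-dimethoxyphenyl)propanal | O=CCCc1cc(OC)c(OC)cc1Br
A2 | alternative 1 | 2,3-dimethoxycyclohexa-2,5-diene-1,4-dione | COC1=C(OC)C(=O)C=CC1=O
A3 | alternative 1 | (3S)-3-[(2-bromo-4,5-dimethoxyphenyl)methyl]-6,7-dimethoxy-2,3-dihydro-1-benzofuran-2,5-diol (both anomers) | OC1Oc2c(OC)c(OC)c(O)cc2[C@@H]1Cc1cc(OC)c(OC)cc1Br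
A4 | alternative 2 | 4-iodo-1,2-dimethoxybenzene | COc1ccc(I)cc1OC
A5 | alternative 2 | (2S)-3-bromo-2-[3,4-dimethoxy-2-(methoxymethoxy)phenyl]propan-1-ol | OC[C@@H](CBr)c1ccc(OC)c(OC)c1OCOC
A6 | alternative 2 | (3S)-3-[3,4-dimethoxy-2-(methoxymethoxy)phenyl]-6,7-dimethoxychroman (same structure as 16) | COc1ccc([C@H]2COc3cc(OC)c(OC)cc3C2)c(OCOC)c1OC
A7 | alternative 3 | 3-[2,5-bis(benzyloxy)-3,4-dimethoxyphenyl]oxetane | COc1c(OCc2ccccc2)cc(C2COC2)c(OCc2ccccc2)c1OC
A8 | alternative 3 | {(2R)-2-[2,5-bis(benzyloxy)-3,4-dimethoxyphenyl]-3-bromopropoxy}trimethylsilane | C[Si](C)(C)OC[C@H](CBr)c1cc(OCc2ccccc2)c(OC)c(OC)c1OCc1ccccc1
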